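The route rests on cutting the cyclohexenone at two bonds: the enone double bond between the side-chain-bearing carbon C2 and the ring CH C3, and the bond between the carbonyl carbon C1 and the gem-dimethyl carbon C6. One flask makes both from two stereodefined fragments: a lithiated serine-derived nitrile adds to an aldol-derived aldehyde (C2–C3; dehydrated in the next step), then iron-hydride hydrogen-atom transfer to an isopropenyl group gives the tertiary C6 radical, which closes 6-exo onto the nitrile carbon, the latent C1 ketone. The step exploits the ring's β-hydroxy-α,α-dimethyl ketone triad C5–C6–C1 next to the enone; C4, C5 and the side-chain centres C7 and C8 are set beforehand.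

Key step: step 8

Assumption: ring atoms are called C1 (C=O), C2 (side-chain-bearing alkene carbon), C3 (alkene CH), C4 (CHMe), C5 (CHOH) and C6 (CMe2), with C7 (carbinol) and C8 (amino carbon) in the side chain; compounds 1, 2, 7, 8, 19, 20 and 25 are taken as commercial.

Step 1
Reactants: 1 (R)-4-benzyl-3-propionyl-1,3-oxazolidin-2-one; 2 methacrolein
Product: 3 (R)-4-benzyl-3-[(2R,3R)-3-hydroxy-2,4-dimethylpent-4-enoyl]-1,3-oxazolidin-2-one
Conditions: Bu2BOTf, iPr2NEt, CH2Cl2, −78 to 0 °C; then pH 7 buffer, MeOH, H2O2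
Reagents that add atoms: none
Why: Evans syn aldol reaction, in which the (Z)-boron enolate reacts through a closed chair transition state with one face shielded by the benzyl group of the auxiliary, should set the methyl-bearing carbon (future C4) and the carbinol carbon (future C5) in the 2,3-syn (2R,3R) sense.

Step 2
Reactants: 3 (R)-4-benzyl-3-[(2R,3R)-3-hydroxy-2,4-dimethylpent-4-enoyl]-1,3-oxazolidin-2-one
Product: 4 (R)-4-benzyl-3-[(2R,3R)-2,4-dimethyl-3-(triethylsilyloxy)pent-4-enoyl]-1,3-oxazolidin-2-one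
Conditions: Et3SiOTf, 2,6-lutidine, CH2Cl2, −78 to 0 °C
Reagents that add atoms: triethylsilyl trifluoromethanesulfonate, CC[Si](CC)(CC)OS(=O)(=O)C(F)(F)F
Why: Silyl ether protection with a silyl triflate masks the future C5 hydroxyl through the basic, radical and mesylation steps without touching a stereocentre.

Step 3
Reactants: 4 (R)-4-benzyl-3-[(2R,3R)-2,4-dimethyl-3-(triethylsilyloxy)pent-4-enoyl]-1,3-oxazolidin-2-one
Product: 5 (2S,3R)-2,4-dimethyl-3-(triethylsilyloxy)pent-4-en-1-ol
Conditions: LiBH4, MeOH (1 equiv), Et2O, 0 °C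
Reagents that add atoms: none
Why: Reductive cleavage of the N-acyl oxazolidinone by hydride attack at the exocyclic imide carbonyl should release the primary alcohol and the auxiliary without epimerising the α-methyl centre.

Step 4
Reactants: 5 (2S,3R)-2,4-dimethyl-3-(triethylsilyloxy)pent-4-en-1-ol
Product: 6 (2R,3R)-2,4-dimethyl-3-(triethylsilyloxy)pent-4-enal
Conditions: Dess–Martin periodinane, CH2Cl2, 0 °C to rt
Reagents that add atoms: none
Why: Dess–Martin oxidation gives the α-chiral aldehyde under non-basic conditions that should not epimerise the α-methyl stereocentre.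

Step 5
Reactants: 7 N-Boc-O-methyl-D-serine; 8 acetonitrile
Product: 10 tert-butyl N-[(2R)-4-cyano-1-methoxy-3-oxobutan-2-yl]carbamate, via acyl imidazolide 9 (not isolated)
Conditions: 7, 1,1'-carbonyldiimidazole, THF, rt; then added to LiCH2CN (from 8 and LiN(iPr)2, 3.2 equiv), THF, −78 °C; then aq. HCl (1 mol/L) to pH 4
Reagents that add atoms: none
Why: Claisen-type C-acylation of lithiated acetonitrile by the acyl imidazolide gives the β-ketonitrile, which stays as its enolate until the quench so that the α-amino stereocentre (future C8) should not epimerise.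

Step 6
Reactants: 10 tert-butyl N-[(2R)-4-cyano-1-methoxy-3-oxobutan-2-yl]carbamate
Product: 11 tert-butyl N-[(2R,3S)-4-cyano-3-hydroxy-1-methoxybutan-2-yl]carbamate
Conditions: LiAlH(OtBu)3, EtOH, −78 °C
Reagents that add atoms: none
Why: Chelation-controlled (Cram-chelate) hydride reduction of the carbamate-protected α-amino ketone should deliver hydride to the less hindered face of the chelate and set the anti amino alcohol, the (3S) carbinol that becomes C7.

Step 7
Reactants: 11 tert-butyl N-[(2R,3S)-4-cyano-3-hydroxy-1-methoxybutan-2-yl]carbamate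
Product: 12 tert-butyl (4R,5S)-5-(cyanomethyl)-4-(methoxymethyl)-2,2-dimethyl-1,3-oxazolidine-3-carboxylate
Conditions: 2,2-dimethoxypropane, BF3·OEt2 (cat.), acetone, rt
Reagents that add atoms: 2,2-dimethoxypropane, COC(C)(C)OC
Why: Acid-catalysed N,O-acetalisation locks the anti amino alcohol as the cis-oxazolidine and removes both acidic protons before the carbanion chemistry, leaving the stereocentres unchanged.

Step 8
Reactants: 12 tert-butyl (4R,5S)-5-(cyanomethyl)-4-(methoxymethyl)-2,2-dimethyl-1,3-oxazolidine-3-carboxylate; 6 (2R,3R)-2,4-dimethyl-3-(triethylsilyloxy)pent-4-enal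
Product: 15 tert-butyl (4R,5S)-5-[(3S,4R)-2-hydroxy-3,5,5-trimethyl-6-oxo-4-(triethylsilyloxy)cyclohexyl]-4-(methoxymethyl)-2,2-dimethyl-1,3-oxazolidine-3-carboxylate (epimer mixture at cyclohexyl C1/C2), via aldol adduct 13 (not isolated), via cyclic ketimine 14 (not isolated)
Conditions: 12, LiN(iPr)2, THF, −78 °C, then 6; AcOH, −78 °C to rt; solvent switch to EtOH; Fe(acac)3 (30 mol %), PhSiH3, 60 °C; then AcOH/NaOAc buffer (pH 4.5), THF–H2O, rt
Reagents that add atoms: water, O
Why: Deprotonation of 12 gives the α-cyano carbanion, which adds to aldehyde 6 (nitrile aldol addition) and joins C2 to C3; after the acidic quench the trivalent-iron hydride formed from Fe(acac)3 and PhSiH3 transfers a hydrogen atom to the CH2 terminus of the isopropenyl group, the tertiary C6 radical adds to the nitrile carbon C1, the iminyl radical is reduced and protonated to ketimine 14, and buffered hydrolysis gives the ketone. The closest known reaction types are the aldol addition of lithiated nitriles and the iron-hydride hydrogen-atom-transfer radical cyclisation of alkenyl nitriles to cyclic ketones. The six-membered ring closes in the 6-exo-dig mode. The two new stereocentres (C2 and C3) form without control and need none because both become sp2 in step 9, while C4, C5, C7 and C8 are spectators that these conditions should not epimerise. The step needs Markovnikov hydrogen-atom transfer and ring closure faster than reduction of the radical, which the single electron-rich 1,1-disubstituted alkene, the long-lived tertiary radical and the chain substituents on C4 and C5 should secure. It also needs aldol addition faster than β-elimination of the lithiated nitrile, which the low temperature and the poor leaving ability of the oxazolidine oxygen should secure.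

Step 9
Reactants: 15 tert-butyl (4R,5S)-5-[(3S,4R)-2-hydroxy-3,5,5-trimethyl-6-oxo-4-(triethylsilyloxy)cyclohexyl]-4-(methoxymethyl)-2,2-dimethyl-1,3-oxazolidine-3-carboxylate
Product: 17 tert-butyl (4R,5S)-4-(methoxymethyl)-2,2-dimethyl-5-[(3S,4R)-3,5,5-trimethyl-6-oxo-4-(triethylsilyloxy)cyclohex-1-en-1-yl]-1,3-oxazolidine-3-carboxylate, via mesylate 16 (not isolated)
Conditions: MsCl, Et3N, CH2Cl2, 0 °C; then DBU, rt
Reagents that add atoms: none
Why: Mesylation of the only free hydroxyl followed by E1cB β-elimination through the ketone enolate should give the C2=C3 enone from every epimer, erasing the two uncontrolled centres, while C5 (silyl ether) and C6 (no hydrogen) cannot compete.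

Step 10
Reactants: 17 tert-butyl (4R,5S)-4-(methoxymethyl)-2,2-dimethyl-5-[(3S,4R)-3,5,5-trimethyl-6-oxo-4-(triethylsilyloxy)cyclohex-1-en-1-yl]-1,3-oxazolidine-3-carboxylate
Product: 18 (4S,5R)-2-[(1S,2R)-2-amino-1-hydroxy-3-methoxypropyl]-5-hydroxy-4,6,6-trimethylcyclohex-2-en-1-one hydrochloride
Conditions: HCl (3 mol/L in MeOH), 0 °C to rt
Reagents that add atoms: hydrogen chloride, Cl
Why: Acidolysis (global deprotection) cleaves the Boc group, the N,O-acetonide and the triethylsilyl ether in one operation and keeps the amine as its hydrochloride so that it cannot condense with the ring ketone.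

Step 11
Reactants: 19 (S)-citronellal; 20 (E)-oct-4-ene
Product: 21 (3S)-3-methyldec-6-enal (E/Z mixture)
Conditions: second-generation Grubbs catalyst RuCl2(=CHPh)(PCy3)(H2IMes) (3 mol %), excess 20, CH2Cl2, 40 °C
Reagents that add atoms: none
Why: Olefin cross-metathesis swaps the isopropylidene terminus of the chiral-pool aldehyde for a butylidene group, with the stereocentre untouched and the alkene geometry irrelevant because the alkene is hydrogenated next.

Step 12
Reactants: 21 (3S)-3-methyldec-6-enal
Product: 22 (S)-3-methyldecanal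
Conditions: H2 (1 atm), Pd/C, EtOAc, rt
Reagents that add atoms: none
Why: Heterogeneous catalytic hydrogenation should saturate the disubstituted alkene in the presence of the aliphatic aldehyde and leave the methyl-bearing stereocentre unchanged.

Step 13
Reactants: 22 (S)-3-methyldecanal
Product: 23 (4S,6S)-6-methyltridec-1-en-4-ol
Conditions: CH2=CHCH2SnBu3, Ti(OiPr)4 (10 mol %), (S)-BINOL (10 mol %), 4 Å molecular sieves, CH2Cl2, −20 °C; aq. NaHCO3
Reagents that add atoms: allyltributylstannane, C=CC[Sn](CCCC)(CCCC)CCCC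
Why: Keck asymmetric allylation, in which the (S)-BINOL–titanium Lewis acid should direct allyl transfer to the Si face of the aldehyde under catalyst control (the β-methyl centre exerting little bias), sets the (4S) carbinol.

Step 14
Reactants: 23 (4S,6S)-6-methyltridec-1-en-4-ol
Product: 24 (4S,6S)-4-methoxy-6-methyltridec-1-ene
Conditions: NaH, MeI, THF, 0 °C to rt
Reagents that add atoms: iodomethane, CI
Why: Williamson etherification of the sodium alkoxide installs the methyl ether without affecting either stereocentre.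

Step 15
Reactants: 24 (4S,6S)-4-methoxy-6-methyltridec-1-ene; 25 pent-4-enoic acid
Product: 26 (4E,7R,9S)-7-methoxy-9-methylhexadec-4-enoic acid
Conditions: second-generation Grubbs catalyst RuCl2(=CHPh)(PCy3)(H2IMes) (5 mol %), 25 (3 equiv), CH2Cl2, 40 °C; chromatography on AgNO3-impregnated silica
Reagents that add atoms: none
Why: Olefin cross-metathesis of two unhindered terminal alkenes, driven by loss of ethylene, should give mainly the E-alkene under thermodynamic control, the minor Z-isomer being removed on silver nitrate-impregnated silica.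

Step 16
Reactants: 26 (4E,7R,9S)-7-methoxy-9-methylhexadec-4-enoic acid; 18 (4S,5R)-2-[(1S,2R)-2-amino-1-hydroxy-3-methoxypropyl]-5-hydroxy-4,6,6-trimethylcyclohex-2-en-1-one hydrochloride
Product: 27 (4E,7R,9S)-N-[(1S,2R)-1-hydroxy-1-[(3S,4R)-4-hydroxy-3,5,5-trimethyl-6-oxocyclohex-1-en-1-yl]-3-methoxypropan-2-yl]-7-methoxy-9-methylhexadec-4-enamide (CNP0168625.1)
Conditions: 26, EDC·HCl, HOBt, CH2Cl2/DMF, 0 °C; then 18, iPr2NEt, 0 °C to rt
Reagents that add atoms: none
Why: Carbodiimide/HOBt amide coupling, in which the amine is liberated in the presence of the pre-formed active ester, should acylate nitrogen much faster than either secondary alcohol and give the target with all stereocentres unchanged.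

Compound list
1 | (R)-4-benzyl-3-propionyl-1,3-oxazolidin-2-one | CCC(=O)N1[C@H](Cc2ccccc2)COC1=O | starting material
2 | methacrolein | CC(=C)C=O | starting material
3 | (R)-4-benzyl-3-[(2R,3R)-3-hydroxy-2,4-dimethylpent-4-enoyl]-1,3-oxazolidin-2-one | O=C1OC[C@@H](Cc2ccccc2)N1C(=O)[C@H](C)[C@@H](O)C(C)=C | intermediate
4 | (R)-4-benzyl-3-[(2R,3R)-2,4-dimethyl-3-(triethylsilyloxy)pent-4-enoyl]-1,3-oxazolidin-2-one | O=C1OC[C@@H](Cc2ccccc2)N1C(=O)[C@H](C)[C@@H](O[Si](CC)(CC)CC)C(C)=C | intermediate
5 | (2S,3R)-2,4-dimethyl-3-(triethylsilyloxy)pent-4-en-1-ol | OC[C@H](C)[C@@H](O[Si](CC)(CC)CC)C(C)=C | intermediate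
6 | (2R,3R)-2,4-dimethyl-3-(triethylsilyloxy)pent-4-enal | O=C[C@H](C)[C@@H](O[Si](CC)(CC)CC)C(C)=C | intermediate
7 | N-Boc-O-methyl-D-serine, (2R)-2-[(tert-butoxycarbonyl)amino]-3-methoxypropanoic acid | CC(C)(C)OC(=O)N[C@H](COC)C(O)=O | starting material
8 | acetonitrile | CC#N | starting material
9 | tert-butyl N-[(2R)-1-(imidazol-1-yl)-3-methoxy-1-oxopropan-2-yl]carbamate (acyl imidazolide) | CC(C)(C)OC(=O)N[C@H](COC)C(=O)n1ccnc1 | intermediate (not isolated)
10 | tert-butyl N-[(2R)-4-cyano-1-methoxy-3-oxobutan-2-yl]carbamate | CC(C)(C)OC(=O)N[C@H](COC)C(=O)CC#N | intermediate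
11 | tert-butyl N-[(2R,3S)-4-cyano-3-hydroxy-1-methoxybutan-2-yl]carbamate | CC(C)(C)OC(=O)N[C@H](COC)[C@@H](O)CC#N | intermediate
12 | tert-butyl (4R,5S)-5-(cyanomethyl)-4-(methoxymethyl)-2,2-dimethyl-1,3-oxazolidine-3-carboxylate | CC(C)(C)OC(=O)N1[C@H](COC)[C@H](CC#N)OC1(C)C | intermediate
13 | tert-butyl (4R,5S)-5-[(3S,4R)-1-cyano-2-hydroxy-3,5-dimethyl-4-(triethylsilyloxy)hex-5-en-1-yl]-4-(methoxymethyl)-2,2-dimethyl-1,3-oxazolidine-3-carboxylate (epimer mixture at hexenyl C1/C2) | CC(C)(C)OC(=O)N1[C@H](COC)[C@@H](OC1(C)C)C(C#N)C(O)[C@H](C)[C@@H](O[Si](CC)(CC)CC)C(C)=C | intermediate (not isolated)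
14 | tert-butyl (4R,5S)-5-[(3S,4R)-2-hydroxy-6-imino-3,5,5-trimethyl-4-(triethylsilyloxy)cyclohexyl]-4-(methoxymethyl)-2,2-dimethyl-1,3-oxazolidine-3-carboxylate | CC(C)(C)OC(=O)N1[C@H](COC)[C@@H](OC1(C)C)C2C(O)[C@H](C)[C@@H](O[Si](CC)(CC)CC)C(C)(C)C2=N | intermediate (not isolated)
15 | tert-butyl (4R,5S)-5-[(3S,4R)-2-hydroxy-3,5,5-trimethyl-6-oxo-4-(triethylsilyloxy)cyclohexyl]-4-(methoxymethyl)-2,2-dimethyl-1,3-oxazolidine-3-carboxylate (epimer mixture at cyclohexyl C1/C2) | CC(C)(C)OC(=O)N1[C@H](COC)[C@@H](OC1(C)C)C2C(O)[C@H](C)[C@@H](O[Si](CC)(CC)CC)C(C)(C)C2=O | intermediate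
16 | tert-butyl (4R,5S)-4-(methoxymethyl)-2,2-dimethyl-5-[(3R,4R)-3,5,5-trimethyl-2-(methylsulfonyloxy)-6-oxo-4-(triethylsilyloxy)cyclohexyl]-1,3-oxazolidine-3-carboxylate | CC(C)(C)OC(=O)N1[C@H](COC)[C@@H](OC1(C)C)C2C(OS(C)(=O)=O)[C@H](C)[C@@H](O[Si](CC)(CC)CC)C(C)(C)C2=O | intermediate (not isolated)
17 | tert-butyl (4R,5S)-4-(methoxymethyl)-2,2-dimethyl-5-[(3S,4R)-3,5,5-trimethyl-6-oxo-4-(triethylsilyloxy)cyclohex-1-en-1-yl]-1,3-oxazolidine-3-carboxylate | CC(C)(C)OC(=O)N1[C@H](COC)[C@@H](OC1(C)C)C2=C[C@H](C)[C@@H](O[Si](CC)(CC)CC)C(C)(C)C2=O | intermediate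
18 | (4S,5R)-2-[(1S,2R)-2-amino-1-hydroxy-3-methoxypropyl]-5-hydroxy-4,6,6-trimethylcyclohex-2-en-1-one hydrochloride | Cl.N[C@H](COC)[C@@H](O)C1=C[C@H](C)[C@@H](O)C(C)(C)C1=O | intermediate
19 | (S)-citronellal | CC(C)=CCC[C@H](C)CC=O | starting material
20 | (E)-oct-4-ene | CCC/C=C/CCC | starting material
21 | (3S)-3-methyldec-6-enal (E/Z mixture) | CCCC=CCC[C@H](C)CC=O | intermediate
22 | (S)-3-methyldecanal | CCCCCCC[C@H](C)CC=O | intermediate
23 | (4S,6S)-6-methyltridec-1-en-4-ol | CCCCCCC[C@H](C)C[C@H](CC=C)O | intermediate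
24 | (4S,6S)-4-methoxy-6-methyltridec-1-ene | CCCCCCC[C@H](C)C[C@H](CC=C)OC | intermediate
25 | pent-4-enoic acid | OC(=O)CCC=C | starting material
26 | (4E,7R,9S)-7-methoxy-9-methylhexadec-4-enoic acid | CCCCCCC[C@H](C)C[C@H](C/C=C/CCC(O)=O)OC | intermediate
27 | (4E,7R,9S)-N-[(1S,2R)-1-hydroxy-1-[(3S,4R)-4-hydroxy-3,5,5-trimethyl-6-oxocyclohex-1-en-1-yl]-3-methoxypropan-2-yl]-7-methoxy-9-methylhexadec-4-enamide | CCCCCCC[C@H](C)C[C@H](C/C=C/CCC(=O)N[C@H](COC)[C@@H](O)C1=C[C@H](C)[C@@H](O)C(C)(C)C1=O)OC | target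

Total step count: 16.
Longest linear sequence: 8 steps (steps 1, 2, 3, 4, 8, 9, 10, 16).

Steps most likely to fail

Step 8. The lithiated nitrile may fragment by β-elimination (opening of the oxazolidine) before it adds to the aldehyde. After hydrogen-atom transfer the tertiary radical may be reduced (net hydrogenation of the isopropenyl group) faster than it closes onto the α-branched nitrile. The hindered ketimine may also hydrolyse slowly. The fallback builds the ring before the side chain is attached, so that the carbanion carries no β-oxygen and the nitrile is unbranched. It sets out from 6: addition of LiCH2CN (from 8) should give the β-hydroxy nitrile (4S,5R)-3-hydroxy-4,6-dimethyl-5-(triethylsilyloxy)hept-6-enenitrile F1. The same Fe(acac)3/PhSiH3 radical cyclisation and buffered hydrolysis should give (3R,4S)-5-hydroxy-2,2,4-trimethyl-3-(triethylsilyloxy)cyclohexan-1-one F2. Mesylation and elimination should give (4S,5R)-4,6,6-trimethyl-5-(triethylsilyloxy)cyclohex-2-en-1-one F3, and I2/pyridine the α-iodoenone (4S,5R)-2-iodo-4,6,6-trimethyl-5-(triethylsilyloxy)cyclohex-2-en-1-one F4. Reduction of acyl imidazolide 9 with iBu2AlH should give the aldehyde tert-butyl N-[(2R)-1-methoxy-3-oxopropan-2-yl]carbamate F5. Nozaki–Hiyama–Kishi coupling of F4 with F5 (CrCl2, cat. NiCl2, DMF; Felkin–Anh addition expected to favour the anti amino alcohol) should give the allylic alcohol tert-butyl N-[(1S,2R)-1-hydroxy-3-methoxy-1-[(3S,4R)-3,5,5-trimethyl-6-oxo-4-(triethylsilyloxy)cyclohex-1-en-1-yl]propan-2-yl]carbamate F6. Oxazolidine formation with 2,2-dimethoxypropane/BF3·OEt2 returns to 17.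

Step 15. Metathesis gives a thermodynamic E/Z mixture, and self-metathesis of either partner competes, so the pure E-acid may be hard to obtain. The fallback sets the alkene by a chair-like [3,3] rearrangement and sets out from 24. Ozonolysis (O3; PPh3) should give (3R,5S)-3-methoxy-5-methyldodecanal F7. Addition of CH2=CHMgBr should give the allylic alcohol (5R,7S)-5-methoxy-7-methyltetradec-1-en-3-ol F8 (carbinol configuration irrelevant). Johnson–Claisen rearrangement (MeC(OEt)3, cat. EtCO2H, 140 °C) should give ethyl (4E,7R,9S)-7-methoxy-9-methylhexadec-4-enoate F9, and LiOH saponification returns to 26.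

Step 6. The basic hydride may enolise the acidic β-ketonitrile and stall the reduction, or chelation control may give insufficient facial selectivity. The fallback replaces substrate control by reagent control: Corey–Bakshi–Shibata reduction of 10 with the (R)-oxazaborolidine and catecholborane, whose facial preference does not depend on chelation, goes from 10 directly to 11 and makes no new compound.

Further compounds
F1 | step 8 | (4S,5R)-3-hydroxy-4,6-dimethyl-5-(triethylsilyloxy)hept-6-enenitrile (epimer mixture at C3) | N#CCC(O)[C@H](C)[C@@H](O[Si](CC)(CC)CC)C(C)=C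
F2 | step 8 | (3R,4S)-5-hydroxy-2,2,4-trimethyl-3-(triethylsilyloxy)cyclohexan-1-one (epimer mixture at C5) | O=C1CC(O)[C@H](C)[C@@H](O[Si](CC)(CC)CC)C1(C)C
F3 | step 8 | (4S,5R)-4,6,6-trimethyl-5-(triethylsilyloxy)cyclohex-2-en-1-one | O=C1C=C[C@H](C)[C@@H](O[Si](CC)(CC)CC)C1(C)C
F4 | step 8 | (4S,5R)-2-iodo-4,6,6-trimethyl-5-(triethylsilyloxy)cyclohex-2-en-1-one | O=C1C(I)=C[C@H](C)[C@@H](O[Si](CC)(CC)CC)C1(C)C
F5 | step 8 | tert-butyl N-[(2R)-1-methoxy-3-oxopropan-2-yl]carbamate | CC(C)(C)OC(=O)N[C@H](COC)C=O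
F6 | step 8 | tert-butyl N-[(1S,2R)-1-hydroxy-3-methoxy-1-[(3S,4R)-3,5,5-trimethyl-6-oxo-4-(triethylsilyloxy)cyclohex-1-en-1-yl]propan-2-yl]carbamate | CC(C)(C)OC(=O)N[C@H](COC)[C@@H](O)C1=C[C@H](C)[C@@H](O[Si](CC)(CC)CC)C(C)(C)C1=O
F7 | step 15 | (3R,5S)-3-methoxy-5-methyldodecanal | CCCCCCC[C@H](C)C[C@H](CC=O)OC
F8 | step 15 | (5R,7S)-5-methoxy-7-methyltetradec-1-en-3-ol (epimer mixture at C3) | CCCCCCC[C@H](C)C[C@H](CC(O)C=C)OC
F9 | step 15 | ethyl (4E,7R,9S)-7-methoxy-9-methylhexadec-4-enoate | CCCCCCC[C@H](C)C[C@H](C/C=C/CCC(=O)OCC)OC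
F0 | step 6 | none | none
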